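**Retrosynthetic overview**
1. Target 17 is cut at the aryl C6–CH2 bond into chromene 14 and the 6-methylidene trione 16. 16 is made in the flask from the (R)-acylfilicinic acid 8 and CH2=NMe2+ I−, so the coupling is a biomimetic three-component methylene bridging.
2. Feature that allows it: each half has one doubly activated ring CH. In 8 it is C6–H of the cyclohexadienone ring, between C1=O and C5–OH, which takes up CH2 and then becomes the exocyclic enone C6=CH2. In 14 it is C6–H of the benzene ring, between 5-OH and 7-OH, the only free aromatic carbon.
3. 8 comes from Claisen closure (C2–C3) of triketo ester 7, itself from acid chloride 5 and the acetylacetone dianion. The quaternary stereocentre comes from esterase desymmetrisation of malonate 3 (from 1 and 2).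
4. 14 comes from Knoevenagel/oxa-6π closure of the pyran ring on 4-O-MOM phlorbutyrophenone 10 with prenal 11, then MOM removal.
5. Ring order: the trione carbocycle (step 4) and the pyran (step 6) are built in separate branches. The key step forms two C–C bonds and no ring.

Key step: step 8

Assumption: all β-triketone units are written as one enol tautomer of a fast equilibrium, and the CIP descriptors refer to the tautomer drawn.
Assumption: pig liver esterase is taken to give the (R)-half-ester 4, as its active-site model predicts for a 2-methylmalonate with a long lipophilic second substituent. The configuration of 4 is to be proven by correlation before it is carried on.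

**Step 1**
Reactants: 1 dimethyl 2-methylmalonate; 2 geranyl bromide
Product: 3 dimethyl 2-geranyl-2-methylmalonate
Conditions: NaH (1.05 equiv), THF, 0 °C; then 2, 0 °C → rt
Reagents that add atoms: none
Why: Malonic ester alkylation (SN2 of the sodium enolate on the primary allylic bromide) should build the quaternary carbon with the E-alkene untouched; no stereocentre arises because the two ester groups are identical.

**Step 2**
Reactants: 3 dimethyl 2-geranyl-2-methylmalonate
Product: 4 (2R,4E)-2-(methoxycarbonyl)-2,5,9-trimethyldeca-4,8-dienoic acid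
Conditions: pig liver esterase, 0.1 M phosphate buffer pH 7.5, DMSO (10 vol %), 25 °C; then 1 M HCl to pH 2
Reagents that add atoms: water, O
Why: Enzymatic desymmetrisation of a prochiral 2,2-disubstituted malonate, in which the esterase hydrolyses one of the two enantiotopic ester groups and so sets the quaternary stereocentre, the geranyl chain in the large hydrophobic pocket being expected to lead to the (R)-half-ester, which is not hydrolysed further.

**Step 3**
Reactants: 4 (R)-half-ester
Product: 5 methyl (2S,4E)-2-(chlorocarbonyl)-2,5,9-trimethyldeca-4,8-dienoate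
Conditions: 1-chloro-N,N,2-trimethylprop-1-en-1-amine (1.2 equiv), CH2Cl2, 0 °C → rt; volatiles and amide co-product removed under high vacuum
Reagents that add atoms: 1-chloro-N,N,2-trimethylprop-1-en-1-amine (Ghosez's reagent), CC(C)=C(Cl)N(C)C
Why: Acid chloride formation with an α-chloroenamine runs under neutral conditions without HCl, so the trisubstituted alkenes should survive, and the quaternary α-carbon excludes ketene formation and epimerisation (the change of descriptor is a CIP priority change only).

**Step 4**
Reactants: 5 acid chloride; 6 pentane-2,4-dione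
Product: 8 (4R)-2-acetyl-4-geranyl-3,5-dihydroxy-4-methylcyclohexa-2,5-dien-1-one, via triketo ester 7 (not isolated)
Conditions: 6 (2.5 equiv), LDA (2.0 equiv per diketone), THF, 0 °C; 5 added at −78 °C; → rt, then 50 °C; 1 M HCl, 0 °C
Reagents that add atoms: none
Why: γ-Acylation of the β-diketone 1,3-dianion at its terminal carbon by the acid chloride is followed by intramolecular Claisen (Dieckmann-type, 6-exo-trig) condensation of the central diketone carbon onto the neighbouring methyl ester, the biomimetic polyketide ring closure; the acid chloride arm becomes C5 next to C6–H and the ester arm becomes C3 next to the acetyl-bearing C2, so the configuration of 4 is carried unchanged to C4.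

**Step 5**
Reactants: 9 1-(2,4,6-trihydroxyphenyl)butan-1-one
Product: 10 1-[2,6-dihydroxy-4-(methoxymethoxy)phenyl]butan-1-one
Conditions: MOMCl (1.0 equiv), i-Pr2NEt (1.1 equiv), CH2Cl2, 0 °C
Reagents that add atoms: chloromethyl methyl ether, COCCl
Why: Williamson-type O-alkylation should take place at the 4-OH, which is the most acidic hydroxyl, the least hindered, and not hydrogen-bonded to the ketone.

**Step 6**
Reactants: 10 4-O-MOM phlorbutyrophenone; 11 3-methylbut-2-enal
Product: 13 1-[7-hydroxy-5-(methoxymethoxy)-2,2-dimethyl-2H-chromen-8-yl]butan-1-one, via ortho-quinone methide 12 (not isolated)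
Conditions: 11 (1.2 equiv), ethylenediammonium diacetate (20 mol %), toluene, 110 °C
Reagents that add atoms: none
Why: Amine-catalysed Knoevenagel-type condensation at C3 gives the ortho-quinone methide, whose oxa-6π electrocyclisation closes the 2H-pyran; with O4 blocked only the oxygen ortho to the acyl group can close, which fixes the 8-acyl pattern and prevents ring-opening/reclosure onto the other oxygen at this temperature.

**Step 7**
Reactants: 13 MOM-protected chromene
Product: 14 1-(5,7-dihydroxy-2,2-dimethyl-2H-chromen-8-yl)butan-1-one
Conditions: 3 M aq. HCl, MeOH (dilute), 25 °C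
Reagents that add atoms: none
Why: Acid-catalysed acetal exchange removes the MOM group while the large excess of methanol traps the methoxymethyl cation as dimethoxymethane, and the chelated aryl ketone and the chromene should tolerate dilute acid at room temperature.

**Step 8**
Reactants: 8 (R)-acylfilicinic acid; 14 chromene
Product: 17 (4R)-2-acetyl-6-[(8-butanoyl-5,7-dihydroxy-2,2-dimethyl-2H-chromen-6-yl)methyl]-4-geranyl-3,5-dihydroxy-4-methylcyclohexa-2,5-dien-1-one, via Mannich base 15 (not isolated), via methylene trione 16 (not isolated)
Conditions: 8, CH2=NMe2+ I− (1.0 equiv), i-Pr2NEt (1.05 equiv), MeCN, 0 °C → rt; then 14 (1.05 equiv), 65 °C; cold dilute citric acid work-up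
Reagents that add atoms: N,N-dimethylmethyleneiminium iodide (Eschenmoser's salt), C[N+](C)=C.[I-]
Why: The vinylogous-acid carbon C6 of 8 adds to the iminium ion (Mannich reaction) to give 15, which on warming loses dimethylamine by E1cB to the 6-methylidene trione 16, an ortho-quinone-methide-like acceptor, and C6 of 14 then adds to its CH2 terminus (Friedel–Crafts-type conjugate addition) before enolisation and rearomatisation give 17. The closest known reaction type is the Mannich-base route to methylene-bridged acylphloroglucinol–filicinic acid dimers and the capture of alkylidene triones by acylphloroglucinols, which mirrors the presumed biosynthetic coupling of the two monomers through a C1 unit. No ring is closed in this step. No stereocentre is created, and the quaternary C4 bears no hydrogen and is not touched, so its configuration is that set in step 2. The step needs cross- over homo-coupling and C- over O-alkylation: 8 has a single enolic CH and is converted completely to 15 before 14 is added, 14 has a single free aromatic CH, and O-adducts revert under the reversible conditions while the C-adduct does not. The mild base and 65 °C should leave the chromene and geranyl alkenes intact and limit methylene exchange between the halves.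

**Compound list**
1 | dimethyl 2-methylpropanedioate | COC(=O)C(C)C(=O)OC | starting material
2 | geranyl bromide, (2E)-1-bromo-3,7-dimethylocta-2,6-diene | CC(C)=CCC/C(C)=C/CBr | starting material
3 | dimethyl 2-[(2E)-3,7-dimethylocta-2,6-dien-1-yl]-2-methylpropanedioate | COC(=O)C(C)(C/C=C(\C)CCC=C(C)C)C(=O)OC | intermediate
4 | (2R,4E)-2-(methoxycarbonyl)-2,5,9-trimethyldeca-4,8-dienoic acid | OC(=O)[C@@](C)(C/C=C(\C)CCC=C(C)C)C(=O)OC | intermediate
5 | methyl (2S,4E)-2-(chlorocarbonyl)-2,5,9-trimethyldeca-4,8-dienoate | ClC(=O)[C@@](C)(C/C=C(\C)CCC=C(C)C)C(=O)OC | intermediate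
6 | pentane-2,4-dione (acetylacetone) | CC(=O)CC(C)=O | starting material
7 | methyl (2R)-2-[(2E)-3,7-dimethylocta-2,6-dien-1-yl]-2-methyl-3,5,7-trioxooctanoate | CC(=O)CC(=O)CC(=O)[C@@](C)(C/C=C(\C)CCC=C(C)C)C(=O)OC | intermediate
8 | (4R)-2-acetyl-4-[(2E)-3,7-dimethylocta-2,6-dien-1-yl]-3,5-dihydroxy-4-methylcyclohexa-2,5-dien-1-one | C1=C(O)[C@@](C)(C/C=C(\C)CCC=C(C)C)C(O)=C(C(C)=O)C1=O | intermediate
9 | 1-(2,4,6-trihydroxyphenyl)butan-1-one | CCCC(=O)c1c(O)cc(O)cc1O | starting material
10 | 1-[2,6-dihydroxy-4-(methoxymethoxy)phenyl]butan-1-one | CCCC(=O)c1c(O)cc(OCOC)cc1O | intermediate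
11 | 3-methylbut-2-enal (prenal) | CC(C)=CC=O | starting material
12 | 2-butanoyl-3-hydroxy-5-(methoxymethoxy)-6-(3-methylbut-2-en-1-ylidene)cyclohexa-2,4-dien-1-one | CCCC(=O)C1=C(O)C=C(OCOC)C(=CC=C(C)C)C1=O | intermediate
13 | 1-[7-hydroxy-5-(methoxymethoxy)-2,2-dimethyl-2H-chromen-8-yl]butan-1-one | CCCC(=O)c1c(O)cc(OCOC)c2c1OC(C)(C)C=C2 | intermediate
14 | 1-(5,7-dihydroxy-2,2-dimethyl-2H-chromen-8-yl)butan-1-one | CCCC(=O)c1c(O)cc(O)c2c1OC(C)(C)C=C2 | intermediate
15 | (4R)-2-acetyl-6-[(dimethylamino)methyl]-4-[(2E)-3,7-dimethylocta-2,6-dien-1-yl]-3,5-dihydroxy-4-methylcyclohexa-2,5-dien-1-one | CN(C)CC1=C(O)[C@@](C)(C/C=C(\C)CCC=C(C)C)C(O)=C(C(C)=O)C1=O | intermediate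
16 | (4S)-2-acetyl-4-[(2E)-3,7-dimethylocta-2,6-dien-1-yl]-3-hydroxy-4-methyl-6-methylidenecyclohex-2-ene-1,5-dione (same spatial arrangement as 8; descriptor changed by CIP priority) | C=C1C(=O)[C@@](C)(C/C=C(\C)CCC=C(C)C)C(O)=C(C(C)=O)C1=O | intermediate
17 | (4R)-2-acetyl-6-[(8-butanoyl-5,7-dihydroxy-2,2-dimethyl-2H-chromen-6-yl)methyl]-4-[(2E)-3,7-dimethylocta-2,6-dien-1-yl]-3,5-dihydroxy-4-methylcyclohexa-2,5-dien-1-one (CNP0152509.1) | CCCC(=O)c1c(O)c(CC2=C(O)[C@@](C)(C/C=C(\C)CCC=C(C)C)C(O)=C(C(C)=O)C2=O)c(O)c2c1OC(C)(C)C=C2 | target

**Step count and risks**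
Total steps: 8. Longest linear sequence: 5 steps (1, 2, 3, 4, 8); the chromene branch (5, 6, 7) joins at step 8.

Steps most likely to fail:

1. Step 4. The acid chloride may be attacked by oxygen or by the central carbon of the diketone after proton transfer to the monoanion; central-carbon acylation would, after ring closure, give the mirror-image ring and erode enantiomeric purity. Claisen closure onto the hindered ester may also be slow under lithium amide conditions. The fallback sets out from 5 and 6 and comes back at 8. Acetylacetone 6 is silylated twice (Me3SiCl, Et3N; then LDA, Me3SiCl, THF, −78 °C) to 2,4-bis(trimethylsilyloxy)penta-1,3-diene F1. F1 is acylated at its terminal carbon by 5 (CH2Cl2, −78 → 20 °C, catalytic Me3SiOTf if needed), and aqueous work-up gives triketo ester 7, now isolated. 7 is then cyclised separately with DBU in toluene at 60 °C to 8.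

2. Step 2. Discrimination of the enantiotopic ester groups by the esterase may be insufficient or reversed on this very lipophilic, poorly soluble substrate. The fallback sets out from 3 and comes back at 4. 3 is half-saponified with one equivalent of KOH in MeOH to the racemic half-ester F2. F2 is combined with 1-phenylethylamine (the enantiomer that gives the less soluble salt with the (R)-acid) and that salt, 1-phenylethylammonium (2R)-carboxylate F3, is crystallised to constant rotation. The diastereomeric salt of the (S)-acid, 1-phenylethylammonium (2S)-carboxylate F4, stays in the mother liquor; a trial crystallisation settles the choice of amine enantiomer. Acidification of F3 gives 4.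

3. Step 8. Reversible methylene transfer between the halves and homo-coupling may give symmetrical methylene-bis products, or elimination from the Mannich base may be incomplete at a temperature the chromene tolerates. The fallback sets out from 8 and comes back at 17. 8 is condensed with aqueous formaldehyde and thiophenol (EtOH, catalytic piperidine, rt; Knoevenagel/thia-Michael) to the isolable 6-(phenylthiomethyl) compound F5. F5 is oxidised at sulfur with NaIO4 (MeOH–H2O, 0 °C) to the sulfoxide F6, a mixture at sulfur. F6 is stirred with 14 and NaHCO3 in THF at 25–40 °C: β-elimination of benzenesulfenate releases 16 slowly, without amine, in the presence of 14 and should give 17.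

**Further compounds**
F1 | step 4 | 2,4-bis(trimethylsilyloxy)penta-1,3-diene | C=C(O[Si](C)(C)C)C=C(C)O[Si](C)(C)C
F2 | step 2 | racemic (4E)-2-(methoxycarbonyl)-2,5,9-trimethyldeca-4,8-dienoic acid | OC(=O)C(C)(C/C=C(\C)CCC=C(C)C)C(=O)OC
F3 | step 2 | 1-phenylethylammonium (2R,4E)-2-(methoxycarbonyl)-2,5,9-trimethyldeca-4,8-dienoate (hand of the amine not drawn here or in F4) | CC([NH3+])c1ccccc1.[O-]C(=O)[C@@](C)(C/C=C(\C)CCC=C(C)C)C(=O)OC
F4 | step 2 | 1-phenylethylammonium (2S,4E)-2-(methoxycarbonyl)-2,5,9-trimethyldeca-4,8-dienoate | CC([NH3+])c1ccccc1.[O-]C(=O)[C@](C)(C/C=C(\C)CCC=C(C)C)C(=O)OC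
F5 | step 8 | (4S)-2-acetyl-4-[(2E)-3,7-dimethylocta-2,6-dien-1-yl]-3,5-dihydroxy-4-methyl-6-[(phenylsulfanyl)methyl]cyclohexa-2,5-dien-1-one | c1ccccc1SCC2=C(O)[C@@](C)(C/C=C(\C)CCC=C(C)C)C(O)=C(C(C)=O)C2=O
F6 | step 8 | (4S)-2-acetyl-4-[(2E)-3,7-dimethylocta-2,6-dien-1-yl]-3,5-dihydroxy-4-methyl-6-[(phenylsulfinyl)methyl]cyclohexa-2,5-dien-1-one | O=S(c1ccccc1)CC2=C(O)[C@@](C)(C/C=C(\C)CCC=C(C)C)C(O)=C(C(C)=O)C2=O
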